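**Plan**
Retrosynthesis: first the C3–C4 bond of ring C is cut, giving a ring A aldehyde tethered through O1–C2 to a ring B benzylic acetate. Next the O1–C2 ether bond is cut to a ring A phenol and a ring B chloromethyl ketone. Last, the C1′–acyl and C3′–allyl bonds of ring B are cut back to 1,3-bis(methoxymethoxy)benzene, and the side chain to geranyl acetate.
Forward: geranyl acetate is hydrated and brominated. Ring B is substituted by two directed ortho-metalations (allylation at C3′, chloroacetylation at C1′). Ring A is joined by etherification, the oxidation levels are adjusted, ring C is closed in step 12, and the acetals are removed last.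
Enabling feature: C3 is benzylic to ring B, ortho to the 2′-oxygen and para to the 4′-oxygen, so the 2′-phenoxide can expel a leaving group from C3 and give an ortho-quinone methide electrophilic at C3. C4 is a formyl carbon on C4a of ring A, which becomes an acyl anion equivalent under carbene catalysis.
Stereochemistry: the only stereocentre, C3 (S), is set in the C3–C4 bond formation by a chiral triazolylidene catalyst. The E alkene is carried unchanged from geranyl acetate.
Key step: step 12

Assumption: the sense of induction of the aminoindanol-derived triazolium salt in step 12 is taken by analogy with intramolecular Stetter cyclisations; should the first run give the (3R) product, the enantiomeric precatalyst is used in the same way.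

**Step 1**
Reactants: 1 geranyl acetate
Product: 4 (2E)-3,7-dimethyloct-2-ene-1,7-diol, via organomercurial 2 (not isolated), via hydroxy acetate 3 (not isolated)
Conditions: Hg(OAc)2, THF–H2O (1:1), rt; then NaBH4, 3 M NaOH, 0 °C → rt
Reagents that add atoms: water, O
Why: Markovnikov oxymercuration–demercuration should hydrate only the distal trisubstituted alkene, because the 2,3-alkene is deactivated by the allylic acetate, and the alkaline demercuration medium saponifies the acetate while the E alkene is untouched.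

**Step 2**
Reactants: 4 (2E)-3,7-dimethyloct-2-ene-1,7-diol
Product: 5 (6E)-8-bromo-2,6-dimethyloct-6-en-2-ol
Conditions: CBr4, PPh3, CH2Cl2, −20 → 0 °C
Reagents that add atoms: carbon tetrabromide, BrC(Br)(Br)Br
Why: In the Appel reaction the primary allylic alcohol should react far faster than the hindered tertiary alcohol, and SN2 displacement on the alkoxyphosphonium ion at low temperature avoids allylic transposition.

**Step 3**
Reactants: 6 1,3-bis(methoxymethoxy)benzene (2.2 equiv); 5 (6E)-8-bromo-2,6-dimethyloct-6-en-2-ol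
Product: 8 (6E)-8-[2,6-bis(methoxymethoxy)phenyl]-2,6-dimethyloct-6-en-2-ol, via aryllithium 7 (not isolated)
Conditions: n-BuLi (2.1 equiv), THF, 0 °C → rt; CuI (10 mol %), −78 °C; then 5, −78 → 0 °C; aq NH4Cl
Reagents that add atoms: none
Why: Directed ortho-metalation at the carbon flanked by both acetal oxygens is followed by copper-mediated SN2 allylation at the primary carbon of the bromide; one equivalent of 7 serves as base for the hydroxyl of 5 and returns 6, and the E geometry is retained.

**Step 4**
Reactants: 8 (6E)-8-[2,6-bis(methoxymethoxy)phenyl]-2,6-dimethyloct-6-en-2-ol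
Product: 10 2-chloro-1-{3-[(2E)-7-hydroxy-3,7-dimethyloct-2-en-1-yl]-2,4-bis(methoxymethoxy)phenyl}ethan-1-one, via dilithio species 9 (not isolated)
Conditions: n-BuLi (2.3 equiv), TMEDA, THF, −20 → 0 °C; then ClCH2C(O)N(OMe)Me, −78 → −20 °C; aq NH4Cl
Reagents that add atoms: 2-chloro-N-methoxy-N-methylacetamide, CON(C)C(=O)CCl
Why: A second directed ortho-metalation next to one acetal oxygen (the alkoxide uses the first equivalent of base) and acylation of the aryllithium with a Weinreb amide, whose chelated tetrahedral adduct prevents over-addition, should give the chloromethyl ketone.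

**Step 5**
Reactants: 10 2-chloro-1-{3-[(2E)-7-hydroxy-3,7-dimethyloct-2-en-1-yl]-2,4-bis(methoxymethoxy)phenyl}ethan-1-one
Product: 11 2-chloro-1-{2-hydroxy-3-[(2E)-7-hydroxy-3,7-dimethyloct-2-en-1-yl]-4-(methoxymethoxy)phenyl}ethan-1-one
Conditions: conc. HCl (cat.), MeOH, 0 °C → rt; pH 7 work-up
Reagents that add atoms: none
Why: Acid-catalysed transacetalisation to methanol should remove only the acetal ortho to the ketone, which is activated by hydrogen bonding to the carbonyl and by steric compression, while the para acetal, the alkene and the tertiary alcohol survive these mild conditions.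

**Step 6**
Reactants: 11 2-chloro-1-{2-hydroxy-3-[(2E)-7-hydroxy-3,7-dimethyloct-2-en-1-yl]-4-(methoxymethoxy)phenyl}ethan-1-one
Product: 12 2-chloro-1-{2-[(tert-butyldimethylsilyl)oxy]-3-[(2E)-7-hydroxy-3,7-dimethyloct-2-en-1-yl]-4-(methoxymethoxy)phenyl}ethan-1-one
Conditions: TBSOTf (1.1 equiv), 2,6-lutidine, CH2Cl2, −78 → −40 °C
Reagents that add atoms: tert-butyldimethylsilyl triflate, CC(C)(C)[Si](C)(C)OS(=O)(=O)C(F)(F)F
Why: Silyl triflate silylation should cap the hindered, hydrogen-bonded phenol faster than the tertiary alcohol at low temperature, and 2,6-lutidine is too weak a base to form the phenoxide that would close a benzofuranone on the chloromethyl ketone.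

**Step 7**
Reactants: 13 2,4,6-trihydroxybenzaldehyde
Product: 14 2-hydroxy-4,6-bis(methoxymethoxy)benzaldehyde
Conditions: MOMCl (2.1 equiv), i-Pr2NEt, CH2Cl2, 0 °C
Reagents that add atoms: chloromethyl methyl ether, COCCl
Why: O-alkylation with the hard chloromethyl ether should stop at the bis-ether because the remaining phenol is hydrogen-bonded to the formyl group and is the least nucleophilic.

**Step 8**
Reactants: 12 silylated chloromethyl ketone; 14 2-hydroxy-4,6-bis(methoxymethoxy)benzaldehyde
Product: 15 2-(2-{2-[(tert-butyldimethylsilyl)oxy]-3-[(2E)-7-hydroxy-3,7-dimethyloct-2-en-1-yl]-4-(methoxymethoxy)phenyl}-2-oxoethoxy)-4,6-bis(methoxymethoxy)benzaldehyde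
Conditions: K2CO3, acetone, rt → 40 °C
Reagents that add atoms: none
Why: Williamson ether synthesis with an activated α-chloro ketone should proceed at low temperature, where the hindered aryl silyl ether survives and the Rap–Stoermer aldol condensation of the product does not set in.

**Step 9**
Reactants: 15 keto aldehyde
Product: 16 racemic 1-{2-[(tert-butyldimethylsilyl)oxy]-3-[(2E)-7-hydroxy-3,7-dimethyloct-2-en-1-yl]-4-(methoxymethoxy)phenyl}-2-[2-(hydroxymethyl)-3,5-bis(methoxymethoxy)phenoxy]ethan-1-ol
Conditions: NaBH4, MeOH–THF, 0 °C; aq NH4Cl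
Reagents that add atoms: none
Why: Borohydride reduction takes both carbonyl groups to the diol under protic, cold conditions that should disfavour silyl migration to the new alkoxide; the carbinol centre is racemic, which is immaterial because it becomes sp2 in step 12.

**Step 10**
Reactants: 16 diol
Product: 17 racemic 2-(2-{2-[(tert-butyldimethylsilyl)oxy]-3-[(2E)-7-hydroxy-3,7-dimethyloct-2-en-1-yl]-4-(methoxymethoxy)phenyl}-2-hydroxyethoxy)-4,6-bis(methoxymethoxy)benzaldehyde
Conditions: Cu(MeCN)4OTf (5 mol %), 2,2′-bipyridine (5 mol %), TEMPO (5 mol %), N-methylimidazole (10 mol %), air, MeCN, rt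
Reagents that add atoms: none
Why: The copper/TEMPO aerobic alcohol oxidation is selective for primary over secondary alcohols for steric reasons, so the electron-rich primary benzylic alcohol should be returned to the aldehyde while the secondary and tertiary alcohols remain.

**Step 11**
Reactants: 17 hydroxy aldehyde
Product: 18 racemic 1-{2-[(tert-butyldimethylsilyl)oxy]-3-[(2E)-7-hydroxy-3,7-dimethyloct-2-en-1-yl]-4-(methoxymethoxy)phenyl}-2-[2-formyl-3,5-bis(methoxymethoxy)phenoxy]ethyl acetate
Conditions: Ac2O, pyridine, DMAP (5 mol %), CH2Cl2, 0 °C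
Reagents that add atoms: acetic anhydride, CC(=O)OC(C)=O
Why: DMAP-catalysed acetylation should esterify the secondary benzylic alcohol and leave the much more hindered tertiary alcohol, installing the leaving group for the quinone methide.

**Step 12**
Reactants: 18 benzylic acetate
Product: 20 (3S)-3-{2-hydroxy-3-[(2E)-7-hydroxy-3,7-dimethyloct-2-en-1-yl]-4-(methoxymethoxy)phenyl}-5,7-bis(methoxymethoxy)chroman-4-one, via ortho-quinone methide 19 (not isolated)
Conditions: (5aR,10bS)-2-(pentafluorophenyl)-5a,10b-dihydro-4H,6H-indeno[2,1-b][1,2,4]triazolo[4,3-d][1,4]oxazin-2-ium tetrafluoroborate (20 mol %), KN(SiMe3)2 (18 mol %), THF, −40 °C; then CsF (1.2 equiv), 18-crown-6, −40 → 0 °C; AcOH quench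
Reagents that add atoms: none
Why: Proposed new method: Fluoride removes the 2′-silyl group of ring B and the phenoxide expels the benzylic acetate to give the E ortho-quinone methide 19, while the triazolylidene carbene adds to the ring A aldehyde to give a Breslow intermediate whose nucleophilic C4 attacks the methide carbon C3; proton transfer and loss of the carbene then give the ketone and the free 2′-phenol. The closest known reactions are the intramolecular Stetter reaction of salicylaldehyde ethers to chroman-4-ones and the carbene-catalysed 1,6-addition of aldehydes to para-quinone methides, and fluoride-generated ortho-quinone methides are known to tolerate carbene catalysis. Ring C closes in a 6-exo-trig mode onto the exocyclic C3=C1′ bond. The C3 stereocentre is set in the C–C bond-forming event under catalyst control: the aminoindanol backbone shields one face of the Breslow enol, and a hydrogen bond from its hydroxyl to the quinone methide oxygen fixes a closed transition state that presents one face of the single (E) methide. The step needs acylation at C3 to outrun [1,5]-hydrogen shift, acetate return and dimerisation of 19, which is secured by forming the Breslow intermediate before fluoride is added and by the intramolecular six-membered delivery; the neutral phenol product and the weak acetate base left at the end protect the enolisable C3–H from racemisation.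

**Step 13**
Reactants: 20 tris(methoxymethyl) ether
Product: 21 (3S)-3-{2,4-dihydroxy-3-[(2E)-7-hydroxy-3,7-dimethyloct-2-en-1-yl]phenyl}-5,7-dihydroxychroman-4-one
Conditions: ZnBr2, n-PrSH, CH2Cl2, 0 °C, 10 min
Reagents that add atoms: none
Why: Lewis acid-assisted transfer of the three methoxymethyl groups to the thiol (transacetalisation to a formaldehyde dithioacetal) is complete within minutes at 0 °C, which should spare the C3 stereocentre, the trisubstituted alkene next to the phenols and the tertiary alcohol.

**Compound list**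
1 | geranyl acetate, (2E)-3,7-dimethylocta-2,6-dien-1-yl acetate | CC(C)=CCC/C(C)=C/COC(C)=O | starting material
2 | (2E)-6-(acetoxymercurio)-7-hydroxy-3,7-dimethyloct-2-en-1-yl acetate | CC(C)(O)C([Hg]OC(C)=O)CC/C(C)=C/COC(C)=O | intermediate
3 | (2E)-7-hydroxy-3,7-dimethyloct-2-en-1-yl acetate | CC(C)(O)CCC/C(C)=C/COC(C)=O | intermediate
4 | (2E)-3,7-dimethyloct-2-ene-1,7-diol | CC(C)(O)CCC/C(C)=C/CO | intermediate
5 | (6E)-8-bromo-2,6-dimethyloct-6-en-2-ol | CC(C)(O)CCC/C(C)=C/CBr | intermediate
6 | 1,3-bis(methoxymethoxy)benzene | COCOc1cccc(OCOC)c1 | starting material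
7 | 2,6-bis(methoxymethoxy)phenyllithium | [Li]c1c(OCOC)cccc1OCOC | intermediate
8 | (6E)-8-[2,6-bis(methoxymethoxy)phenyl]-2,6-dimethyloct-6-en-2-ol | C/C(=C\Cc1c(OCOC)cccc1OCOC)CCCC(C)(C)O | intermediate
9 | lithium alkoxide of 8 lithiated at the ring carbon ortho to one acetal oxygen | C/C(=C\Cc1c(OCOC)ccc([Li])c1OCOC)CCCC(C)(C)O[Li] | intermediate
10 | 2-chloro-1-{3-[(2E)-7-hydroxy-3,7-dimethyloct-2-en-1-yl]-2,4-bis(methoxymethoxy)phenyl}ethan-1-one | C/C(=C\Cc1c(OCOC)ccc(C(=O)CCl)c1OCOC)CCCC(C)(C)O | intermediate
11 | 2-chloro-1-{2-hydroxy-3-[(2E)-7-hydroxy-3,7-dimethyloct-2-en-1-yl]-4-(methoxymethoxy)phenyl}ethan-1-one | C/C(=C\Cc1c(OCOC)ccc(C(=O)CCl)c1O)CCCC(C)(C)O | intermediate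
12 | 2-chloro-1-{2-[(tert-butyldimethylsilyl)oxy]-3-[(2E)-7-hydroxy-3,7-dimethyloct-2-en-1-yl]-4-(methoxymethoxy)phenyl}ethan-1-one | C/C(=C\Cc1c(OCOC)ccc(C(=O)CCl)c1O[Si](C)(C)C(C)(C)C)CCCC(C)(C)O | intermediate
13 | 2,4,6-trihydroxybenzaldehyde | O=Cc1c(O)cc(O)cc1O | starting material
14 | 2-hydroxy-4,6-bis(methoxymethoxy)benzaldehyde | COCOc1cc(O)c(C=O)c(OCOC)c1 | intermediate
15 | 2-(2-{2-[(tert-butyldimethylsilyl)oxy]-3-[(2E)-7-hydroxy-3,7-dimethyloct-2-en-1-yl]-4-(methoxymethoxy)phenyl}-2-oxoethoxy)-4,6-bis(methoxymethoxy)benzaldehyde | C/C(=C\Cc1c(OCOC)ccc(C(=O)COc2cc(OCOC)cc(OCOC)c2C=O)c1O[Si](C)(C)C(C)(C)C)CCCC(C)(C)O | intermediate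
16 | racemic 1-{2-[(tert-butyldimethylsilyl)oxy]-3-[(2E)-7-hydroxy-3,7-dimethyloct-2-en-1-yl]-4-(methoxymethoxy)phenyl}-2-[2-(hydroxymethyl)-3,5-bis(methoxymethoxy)phenoxy]ethan-1-ol | C/C(=C\Cc1c(OCOC)ccc(C(O)COc2cc(OCOC)cc(OCOC)c2CO)c1O[Si](C)(C)C(C)(C)C)CCCC(C)(C)O | intermediate
17 | racemic 2-(2-{2-[(tert-butyldimethylsilyl)oxy]-3-[(2E)-7-hydroxy-3,7-dimethyloct-2-en-1-yl]-4-(methoxymethoxy)phenyl}-2-hydroxyethoxy)-4,6-bis(methoxymethoxy)benzaldehyde | C/C(=C\Cc1c(OCOC)ccc(C(O)COc2cc(OCOC)cc(OCOC)c2C=O)c1O[Si](C)(C)C(C)(C)C)CCCC(C)(C)O | intermediate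
18 | racemic 1-{2-[(tert-butyldimethylsilyl)oxy]-3-[(2E)-7-hydroxy-3,7-dimethyloct-2-en-1-yl]-4-(methoxymethoxy)phenyl}-2-[2-formyl-3,5-bis(methoxymethoxy)phenoxy]ethyl acetate | C/C(=C\Cc1c(OCOC)ccc(C(OC(C)=O)COc2cc(OCOC)cc(OCOC)c2C=O)c1O[Si](C)(C)C(C)(C)C)CCCC(C)(C)O | intermediate
19 | E ortho-quinone methide of ring B: 2-{2-[(E)-(2-oxocyclohexa-3,5-dien-1-ylidene)]ethoxy}-4,6-bis(methoxymethoxy)benzaldehyde carrying the methoxymethoxy group at C4 and the (2E)-7-hydroxy-3,7-dimethyloct-2-en-1-yl chain at C3 of the dienone ring | O=C1C(C/C=C(\C)CCCC(C)(C)O)=C(OCOC)C=C/C1=C\COc2cc(OCOC)cc(OCOC)c2C=O | intermediate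
20 | (3S)-3-{2-hydroxy-3-[(2E)-7-hydroxy-3,7-dimethyloct-2-en-1-yl]-4-(methoxymethoxy)phenyl}-5,7-bis(methoxymethoxy)chroman-4-one | C/C(=C\Cc1c(OCOC)ccc([C@H]2COc3cc(OCOC)cc(OCOC)c3C2=O)c1O)CCCC(C)(C)O | intermediate
21 | (3S)-3-{2,4-dihydroxy-3-[(2E)-7-hydroxy-3,7-dimethyloct-2-en-1-yl]phenyl}-5,7-dihydroxychroman-4-one | C/C(=C\Cc1c(O)ccc([C@H]2COc3cc(O)cc(O)c3C2=O)c1O)CCCC(C)(C)O | target

**Step count and risks**
Total: 13 steps. Longest linear sequence: 12 steps (steps 1–6 and 8–13; step 7 prepares the ring A partner).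

Steps most likely to fail:

1. Step 12 (Proposed new method). The quinone methide may be consumed by hydrogen shift to the aryl vinyl ether or by oligomerisation before C–C bond formation. Carbene addition to the hindered, electron-rich aldehyde may be slow, facial discrimination may be poor, or C3 may epimerise under base. Fallback with known chemistry, setting out from 15 and returning at 20: an achiral triazolium salt (2-mesityl-6,7-dihydro-5H-pyrrolo[2,1-c][1,2,4]triazol-2-ium chloride) with DBU in THF should close the same C3–C4 bond by an intramolecular crossed benzoin reaction, giving the racemic 3-hydroxychroman-4-one F1. Dehydration with the Burgess reagent in toluene should give the isoflavone F2. Transfer hydrogenation with RuCl(p-cymene)[(S,S)-TsDPEN] in HCO2H–Et3N reduces the enone and then the ketone under dynamic kinetic resolution and should give the cis-(3S,4S)-isoflavan-4-ol F3. Oxidation with Dess–Martin periodinane buffered with NaHCO3 should return the ketone as the (3S)-isoflavanone 2′-silyl ether F4 without touching C3. HF·pyridine in THF at 0 °C then removes the silyl group and the route is rejoined at 20.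

2. Step 13. During acetal cleavage the side-chain alkene may cyclise onto a neighbouring phenol, the tertiary hydroxyl may be lost by ionisation, or C3 may enolise. Fallback setting out from 20 and returning at 21: TMSOTf with 2,2′-bipyridyl in MeCN at 0 °C should exchange the three acetals for silyl ethers under buffered, non-protic conditions, the free phenol and the tertiary alcohol being silylated as well, to give the pentakis(trimethylsilyl) ether F5. Brief solvolysis with citric acid in MeOH at 0 °C should then give 21.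

3. Step 10. The catalyst may stall on the doubly ortho-substituted benzylic alcohol, or discrimination between the primary and the secondary benzylic alcohol may be incomplete. Fallback setting out from 15 and returning at 17, which bypasses diol 16: the aldehyde is masked with HC(OMe)3 and pyridinium p-toluenesulfonate in MeOH as the keto dimethyl acetal F6. The ketone alone is then reduced with NaBH4 to the hydroxy dimethyl acetal F7. The acetal is hydrolysed on wet silica gel with oxalic acid to give 17.

**Further compounds**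
F1 | step 12 | racemic 3-{2-[(tert-butyldimethylsilyl)oxy]-3-[(2E)-7-hydroxy-3,7-dimethyloct-2-en-1-yl]-4-(methoxymethoxy)phenyl}-3-hydroxy-5,7-bis(methoxymethoxy)chroman-4-one | C/C(=C\Cc1c(OCOC)ccc(C2(O)COc3cc(OCOC)cc(OCOC)c3C2=O)c1O[Si](C)(C)C(C)(C)C)CCCC(C)(C)O
F2 | step 12 | 3-{2-[(tert-butyldimethylsilyl)oxy]-3-[(2E)-7-hydroxy-3,7-dimethyloct-2-en-1-yl]-4-(methoxymethoxy)phenyl}-5,7-bis(methoxymethoxy)-4H-chromen-4-one | C/C(=C\Cc1c(OCOC)ccc(-c2coc3cc(OCOC)cc(OCOC)c3c2=O)c1O[Si](C)(C)C(C)(C)C)CCCC(C)(C)O
F3 | step 12 | (3S,4S)-3-{2-[(tert-butyldimethylsilyl)oxy]-3-[(2E)-7-hydroxy-3,7-dimethyloct-2-en-1-yl]-4-(methoxymethoxy)phenyl}-5,7-bis(methoxymethoxy)chroman-4-ol | C/C(=C\Cc1c(OCOC)ccc([C@H]2COc3cc(OCOC)cc(OCOC)c3[C@H]2O)c1O[Si](C)(C)C(C)(C)C)CCCC(C)(C)O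
F4 | step 12 | (3S)-3-{2-[(tert-butyldimethylsilyl)oxy]-3-[(2E)-7-hydroxy-3,7-dimethyloct-2-en-1-yl]-4-(methoxymethoxy)phenyl}-5,7-bis(methoxymethoxy)chroman-4-one | C/C(=C\Cc1c(OCOC)ccc([C@H]2COc3cc(OCOC)cc(OCOC)c3C2=O)c1O[Si](C)(C)C(C)(C)C)CCCC(C)(C)O
F5 | step 13 | (3S)-pentakis(trimethylsilyl) ether of 21 (5-O, 7-O, 2′-O, 4′-O and side-chain O) | C/C(=C\Cc1c(O[Si](C)(C)C)ccc([C@H]2COc3cc(O[Si](C)(C)C)cc(O[Si](C)(C)C)c3C2=O)c1O[Si](C)(C)C)CCCC(C)(C)O[Si](C)(C)C
F6 | step 10 | dimethyl acetal of keto aldehyde 15 | C/C(=C\Cc1c(OCOC)ccc(C(=O)COc2cc(OCOC)cc(OCOC)c2C(OC)OC)c1O[Si](C)(C)C(C)(C)C)CCCC(C)(C)O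
F7 | step 10 | racemic dimethyl acetal of hydroxy aldehyde 17 | C/C(=C\Cc1c(OCOC)ccc(C(O)COc2cc(OCOC)cc(OCOC)c2C(OC)OC)c1O[Si](C)(C)C(C)(C)C)CCCC(C)(C)O
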